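**Plan**

1. Retrosynthesis: the two methoxymethyl (MOM) ethers come off last, then ring A is cut at C5–C6 and C7–C8.
2. Enabling feature: C5 and C7 of ring A both carry oxygen and can be carbonyl-derived. C5 maps onto the C3 ester carbon and C8 onto the C2 methyl group of a 5-aryl-4-pyranone (rings C and B). C7, C6 and the CH2CH2C(CH3)2OH chain with its oxygen map onto the carbonyl carbon, α-carbon and alkyl C–O of 6,6-dimethyl-δ-valerolactone.
3. The pyranone is cut at O1–C2 and C2–C3 (isoflavone numbering) into one amide-acetal carbon and a 2-(arylacetyl)acetoacetate, which is cut further into the ring B arylacetic acid and methyl acetoacetate.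
4. Forward: ring B (resorcinol) receives the prenyl group and a two-carbon arm by two directed lithiations, the derived acid is joined to methyl acetoacetate, ring C is closed with the amide acetal, ring A is closed last from the lactone, then deprotection.
5. Stereochemistry: none to set; the target has no stereocentre and its only alkene carries two identical methyl groups.

Key step: step 8

Remark: enolisable compounds 12, 13 and 18 are drawn as single keto tautomers and organolithium intermediates as covalent C–Li species. The alkene geometry of enaminone 13 is left open because either isomer closes to the same pyranone.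

**Route**

Step 1
Reactants: 1 resorcinol
Product: 2 1,3-bis(methoxymethoxy)benzene
Conditions: MOMCl, i-Pr2NEt, CH2Cl2, 0 °C → rt
Reagents that add atoms: chloromethyl methyl ether, COCCl
Why: Double O-alkylation of the phenols (acetal protection) should install base-stable groups that also serve as directing groups for the two lithiations that follow.

Step 2
Reactants: 2 1,3-bis(methoxymethoxy)benzene; 3 prenyl bromide (1-bromo-3-methylbut-2-ene)
Product: 5 1,3-bis(methoxymethoxy)-2-(3-methylbut-2-enyl)benzene, via 2,6-bis(methoxymethoxy)phenyllithium 4 (not isolated)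
Conditions: n-BuLi, THF, 0 °C → rt; then CuI (10 mol%), 3, −78 °C → rt
Reagents that add atoms: none
Why: Directed ortho-metalation should occur at C2, the position flanked by both MOM ethers, and copper-catalysed SN2 allylation with the primary allylic bromide should give the linear prenyl product.

Step 3
Reactants: 5 1,3-bis(methoxymethoxy)-2-(3-methylbut-2-enyl)benzene
Product: 7 2-[2,4-bis(methoxymethoxy)-3-(3-methylbut-2-enyl)phenyl]ethanol, via [2,4-bis(methoxymethoxy)-3-(3-methylbut-2-enyl)phenyl]lithium 6 (not isolated)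
Conditions: n-BuLi, TMEDA, THF, 0 °C; then ethylene oxide (THF solution), −78 °C → rt; H2O
Reagents that add atoms: ethylene oxide, C1CO1
Why: A second directed ortho-metalation should take place at C4 (C4 and C6 are equivalent and each lies next to one MOM ether), and epoxide ring opening by the aryllithium adds the two-carbon arm.

Step 4
Reactants: 7 2-[2,4-bis(methoxymethoxy)-3-(3-methylbut-2-enyl)phenyl]ethanol
Product: 9 2-[2,4-bis(methoxymethoxy)-3-(3-methylbut-2-enyl)phenyl]acetic acid, via arylacetaldehyde 8 (not isolated)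
Conditions: TEMPO (20 mol%), PhI(OAc)2, MeCN/H2O (1:1), rt
Reagents that add atoms: water, O
Why: Oxoammonium-catalysed oxidation (TEMPO/PhI(OAc)2) should take the primary alcohol through the aldehyde hydrate to the acid without a chlorine-based oxidant, so the prenyl alkene and the acetals are left alone.

Step 5
Reactants: 9 2-[2,4-bis(methoxymethoxy)-3-(3-methylbut-2-enyl)phenyl]acetic acid; 10 methyl acetoacetate
Product: 12 methyl 2-acetyl-4-[2,4-bis(methoxymethoxy)-3-(3-methylbut-2-enyl)phenyl]-3-oxobutanoate, via arylacetyl chloride 11 (not isolated)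
Conditions: 1-chloro-N,N,2-trimethylprop-1-enylamine, CH2Cl2, 0 °C → rt; then 10, MgCl2, pyridine, CH2Cl2, 0 °C → rt
Reagents that add atoms: none
Why: The α-chloroenamine should form the acid chloride without releasing HCl (safe for the MOM ethers), and soft enolisation of methyl acetoacetate as its magnesium chelate (Rathke C-acylation) directs the acyl group to carbon.

Step 6
Reactants: 12 methyl 2-acetyl-4-[2,4-bis(methoxymethoxy)-3-(3-methylbut-2-enyl)phenyl]-3-oxobutanoate
Product: 14 methyl 5-[2,4-bis(methoxymethoxy)-3-(3-methylbut-2-enyl)phenyl]-2-methyl-4-oxo-4H-pyran-3-carboxylate, via enaminone 13 (not isolated)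
Conditions: Me2NCH(OMe)2, toluene, 80 °C; then AcOH (cat.), 60 °C
Reagents that add atoms: N,N-dimethylformamide dimethyl acetal, COC(OC)N(C)C
Why: Enaminone formation at the benzylic methylene (more acidic than the acetyl methyl group) followed by addition–elimination of the acetyl enol oxygen with loss of dimethylamine is the deoxybenzoin-to-isoflavone closure applied to an enolised 2-acyl-1,3-dicarbonyl compound, as known for cyclic triketones, and should give the 4-pyranone.

Step 7
Reactants: 15 2,2-dimethylcyclopentanone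
Product: 16 6,6-dimethyltetrahydro-2H-pyran-2-one
Conditions: m-CPBA, CH2Cl2, 0 °C → rt
Reagents that add atoms: 3-chloroperoxybenzoic acid, OOC(=O)c1cccc(Cl)c1
Why: In the Baeyer–Villiger oxidation the quaternary carbon migrates in preference to the secondary one, so oxygen is inserted next to the gem-dimethyl carbon.

Step 8
Reactants: 14 methyl 5-[2,4-bis(methoxymethoxy)-3-(3-methylbut-2-enyl)phenyl]-2-methyl-4-oxo-4H-pyran-3-carboxylate; 16 6,6-dimethyltetrahydro-2H-pyran-2-one
Product: 19 3-[2,4-bis(methoxymethoxy)-3-(3-methylbut-2-enyl)phenyl]-5,7-dihydroxy-6-(3-hydroxy-3-methylbutyl)-4H-chromen-4-one, via lithiated pyranone ester 17 (not isolated), via ring-opened keto alcohol 18 (not isolated)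
Conditions: LiN(i-Pr)2 (1.1 equiv), THF, −78 °C; 16 (1.2 equiv), −78 °C; LiN(i-Pr)2 (2.5 equiv), −78 → 0 °C; AcOH
Reagents that add atoms: none
Why: Proposed new method: lithium diisopropylamide should remove a proton from the C2 methyl group, which is vinylogously acidified by the C4 ketone and the C3 ester, and carbanion 17 adds to the lactone carbonyl (C7–C8 bond) to give a lactolate that opens on warming to the alkoxide of 18 and so releases the side-chain tertiary oxygen; the second charge of base then forms the enolate–carbanion (dianion over C8 and C6), whose terminal carbon C6 attacks the neighbouring ester carbonyl (C5–C6 bond) with loss of methoxide, and the cyclic 1,3-diketone tautomerises irreversibly to the 5,7-dihydroxy aromatic ring. The closest known reaction types are the acylation of laterally lithiated ortho-toluates and 2-methylchromone-3-carboxylates followed by Claisen (Dieckmann-type) closure to naphthalene-1,3-diols, and the biomimetic cyclisation of β-polycarbonyl dianions; the use of a lactone as acyl donor on a 4-pyranone ester in one operation is not established. Ring A closes in the 6-exo-trig mode, carbanion C6 attacking the exocyclic ester C=O to give the ring C4a–C5–C6–C7–C8–C8a. No stereocentre is formed. The step needs C- rather than O-acylation in the closure (O-acylation would give a fused 2-pyranone), which the dianion with its more nucleophilic terminal carbon and the irreversible aromatisation should secure, and it needs methyl deprotonation rather than base attack at the unsubstituted C6–H carbon of the pyranone or enolisation of the lactone, which the hindered amide base at −78 °C and the staged addition (second portion of base only after the lactone is bound as the lactolate) should secure. The 6-alkyl orientation is fixed by connectivity, because the lactone α-carbon is the only carbon that can reach the ester through a six-membered ring.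

Step 9
Reactants: 19 3-[2,4-bis(methoxymethoxy)-3-(3-methylbut-2-enyl)phenyl]-5,7-dihydroxy-6-(3-hydroxy-3-methylbutyl)-4H-chromen-4-one
Product: 20 3-[2,4-dihydroxy-3-(3-methylbut-2-enyl)phenyl]-5,7-dihydroxy-6-(3-hydroxy-3-methylbutyl)-4H-chromen-4-one (CNP0076924.0)
Conditions: HCl (1 M, MeOH/H2O), rt
Reagents that add atoms: none
Why: Acid-catalysed acetal methanolysis of the two phenolic MOM ethers should be faster at room temperature in dilute acid than ionisation of the tertiary alcohol or protonation of the prenyl alkene.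

**Compound list**

1 | resorcinol | Oc1cccc(O)c1 | starting material
2 | 1,3-bis(methoxymethoxy)benzene | COCOc1cccc(OCOC)c1 | intermediate
3 | prenyl bromide (1-bromo-3-methylbut-2-ene) | CC(C)=CCBr | starting material
4 | 2,6-bis(methoxymethoxy)phenyllithium | [Li]c1c(OCOC)cccc1OCOC | intermediate
5 | 1,3-bis(methoxymethoxy)-2-(3-methylbut-2-enyl)benzene | COCOc1cccc(OCOC)c1CC=C(C)C | intermediate
6 | [2,4-bis(methoxymethoxy)-3-(3-methylbut-2-enyl)phenyl]lithium | [Li]c1ccc(OCOC)c(CC=C(C)C)c1OCOC | intermediate
7 | 2-[2,4-bis(methoxymethoxy)-3-(3-methylbut-2-enyl)phenyl]ethanol | OCCc1ccc(OCOC)c(CC=C(C)C)c1OCOC | intermediate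
8 | 2-[2,4-bis(methoxymethoxy)-3-(3-methylbut-2-enyl)phenyl]acetaldehyde | O=CCc1ccc(OCOC)c(CC=C(C)C)c1OCOC | intermediate
9 | 2-[2,4-bis(methoxymethoxy)-3-(3-methylbut-2-enyl)phenyl]acetic acid | OC(=O)Cc1ccc(OCOC)c(CC=C(C)C)c1OCOC | intermediate
10 | methyl acetoacetate | COC(=O)CC(C)=O | starting material
11 | 2-[2,4-bis(methoxymethoxy)-3-(3-methylbut-2-enyl)phenyl]acetyl chloride | ClC(=O)Cc1ccc(OCOC)c(CC=C(C)C)c1OCOC | intermediate
12 | methyl 2-acetyl-4-[2,4-bis(methoxymethoxy)-3-(3-methylbut-2-enyl)phenyl]-3-oxobutanoate | COC(=O)C(C(C)=O)C(=O)Cc1ccc(OCOC)c(CC=C(C)C)c1OCOC | intermediate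
13 | methyl 2-acetyl-4-[2,4-bis(methoxymethoxy)-3-(3-methylbut-2-enyl)phenyl]-5-(dimethylamino)-3-oxopent-4-enoate (alkene geometry open) | COC(=O)C(C(C)=O)C(=O)C(=CN(C)C)c1ccc(OCOC)c(CC=C(C)C)c1OCOC | intermediate
14 | methyl 5-[2,4-bis(methoxymethoxy)-3-(3-methylbut-2-enyl)phenyl]-2-methyl-4-oxo-4H-pyran-3-carboxylate | COC(=O)c1c(C)occ(-c2ccc(OCOC)c(CC=C(C)C)c2OCOC)c1=O | intermediate
15 | 2,2-dimethylcyclopentanone | CC1(C)CCCC1=O | starting material
16 | 6,6-dimethyltetrahydro-2H-pyran-2-one | CC1(C)CCCC(=O)O1 | intermediate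
17 | methyl 5-[2,4-bis(methoxymethoxy)-3-(3-methylbut-2-enyl)phenyl]-2-(lithiomethyl)-4-oxo-4H-pyran-3-carboxylate | [Li]Cc1occ(-c2ccc(OCOC)c(CC=C(C)C)c2OCOC)c(=O)c1C(=O)OC | intermediate
18 | methyl 5-[2,4-bis(methoxymethoxy)-3-(3-methylbut-2-enyl)phenyl]-2-(6-hydroxy-6-methyl-2-oxoheptyl)-4-oxo-4H-pyran-3-carboxylate | COC(=O)c1c(CC(=O)CCCC(C)(C)O)occ(-c2ccc(OCOC)c(CC=C(C)C)c2OCOC)c1=O | intermediate
19 | 3-[2,4-bis(methoxymethoxy)-3-(3-methylbut-2-enyl)phenyl]-5,7-dihydroxy-6-(3-hydroxy-3-methylbutyl)-4H-chromen-4-one | CC(C)=CCc1c(OCOC)ccc(-c2coc3cc(O)c(CCC(C)(C)O)c(O)c3c2=O)c1OCOC | intermediate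
20 | 3-[2,4-dihydroxy-3-(3-methylbut-2-enyl)phenyl]-5,7-dihydroxy-6-(3-hydroxy-3-methylbutyl)-4H-chromen-4-one | CC(C)=CCc1c(O)ccc(-c2coc3cc(O)c(CCC(C)(C)O)c(O)c3c2=O)c1O | target

**Count**

Total steps: 9. Longest linear sequence: 8 steps (steps 1–6, 8, 9); step 7 is a one-step branch.

**Steps most likely to fail**

1. Step 8 (the proposed new method).
   - What may go wrong: the lactone may be enolised by the carbanion or by free amide base instead of being attacked at carbonyl. The acidic C8 methylene of the first-formed ketone may quench unreacted carbanion and stall conversion. The closure may proceed by O-acylation, and base may add to the unsubstituted C6–H carbon of the pyranone.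
   - Fallback (known chemistry, the same two bonds made in two separate operations): it sets out from 16 and 14 and comes back at 19. Aminolysis of 16 with MeNH(OMe)·HCl and i-PrMgCl should give 5-hydroxy-N-methoxy-N,5-dimethylhexanamide F1. Et3SiOSO2CF3 and 2,6-lutidine convert it into N-methoxy-N,5-dimethyl-5-(triethylsilyloxy)hexanamide F2. Carbanion 17, made from 14 with 1.05 equivalents of LiN(i-Pr)2 at −78 °C, is acylated by F2. The chelated tetrahedral adduct persists until the aqueous quench, so neither proton transfer nor a second addition can intervene, and methyl 5-[2,4-bis(methoxymethoxy)-3-(3-methylbut-2-enyl)phenyl]-2-[6-methyl-2-oxo-6-(triethylsilyloxy)heptyl]-4-oxo-4H-pyran-3-carboxylate F3 is isolated. A separate intramolecular Claisen condensation of F3 with LiN(i-Pr)2 (2.5 equiv, THF, −78 → 0 °C), or NaH in THF if O-acylation competes, should give 3-[2,4-bis(methoxymethoxy)-3-(3-methylbut-2-enyl)phenyl]-5,7-dihydroxy-6-[3-methyl-3-(triethylsilyloxy)butyl]-4H-chromen-4-one F4. Bu4NF in THF removes the silyl group and returns 19.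

2. Step 6.
   - What may go wrong: condensation may take place at the acetyl methyl group instead of the hindered benzylic methylene. The amide acetal may O-methylate the acidic triketone enol. Liberated dimethylamine or methanol may cause retro-Claisen loss of the acetyl group.
   - Fallback (aryl–pyranone bond by cross-coupling): it sets out from 5 and 10 and comes back at 14. Aryllithium 6, generated from 5 as in step 3, is quenched with 2-isopropoxy-4,4,5,5-tetramethyl-1,3,2-dioxaborolane to give 2-[2,4-bis(methoxymethoxy)-3-(3-methylbut-2-enyl)phenyl]-4,4,5,5-tetramethyl-1,3,2-dioxaborolane F5. Separately, 10 is C-acetylated (AcCl, MgCl2, pyridine) to methyl 2-acetyl-3-oxobutanoate F6, in which only methyl groups can condense. Me2NCH(OMe)2 gives methyl (E)-2-acetyl-5-(dimethylamino)-3-oxopent-4-enoate F7, which closes under acid catalysis to methyl 2-methyl-4-oxo-4H-pyran-3-carboxylate F8. Electrophilic bromination at C5 (Br2, pyridine, CH2Cl2, 0 °C) gives methyl 5-bromo-2-methyl-4-oxo-4H-pyran-3-carboxylate F9. Suzuki–Miyaura coupling of F9 with F5 (Pd(OAc)2, SPhos, K3PO4, dioxane/H2O, 80 °C) should give 14.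

3. Step 9.
   - What may go wrong: before both acetals are cleaved, the tertiary alcohol may ionise and cyclise onto the C5 or C7 hydroxyl to give a chroman. The 2'-hydroxyl may also cyclise onto the protonated prenyl alkene.
   - Fallback (exchange the acid-labile groups before the tertiary alcohol exists): it sets out from 14 and comes back at 20. HCl in MeOH converts 14 into methyl 5-[2,4-dihydroxy-3-(3-methylbut-2-enyl)phenyl]-2-methyl-4-oxo-4H-pyran-3-carboxylate F10. t-BuMe2SiCl and imidazole in DMF give methyl 5-[2,4-bis(tert-butyldimethylsilyloxy)-3-(3-methylbut-2-enyl)phenyl]-2-methyl-4-oxo-4H-pyran-3-carboxylate F11. The annulation with 16 under the conditions of step 8 then runs through the lithiated bis-silyl pyranone ester F12 and the ring-opened bis-silyl keto alcohol F13 to 3-[2,4-bis(tert-butyldimethylsilyloxy)-3-(3-methylbut-2-enyl)phenyl]-5,7-dihydroxy-6-(3-hydroxy-3-methylbutyl)-4H-chromen-4-one F14. Partial loss of an aryl silyl ether to lithium methoxide in that step would only anticipate the last operation. Bu4NF buffered with AcOH in THF at 0 °C then releases 20 without acid.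

**Further compounds**

F1 | step 8 | 5-hydroxy-N-methoxy-N,5-dimethylhexanamide | CON(C)C(=O)CCCC(C)(C)O
F2 | step 8 | N-methoxy-N,5-dimethyl-5-(triethylsilyloxy)hexanamide | CON(C)C(=O)CCCC(C)(C)O[Si](CC)(CC)CC
F3 | step 8 | methyl 5-[2,4-bis(methoxymethoxy)-3-(3-methylbut-2-enyl)phenyl]-2-[6-methyl-2-oxo-6-(triethylsilyloxy)heptyl]-4-oxo-4H-pyran-3-carboxylate | COC(=O)c1c(CC(=O)CCCC(C)(C)O[Si](CC)(CC)CC)occ(-c2ccc(OCOC)c(CC=C(C)C)c2OCOC)c1=O
F4 | step 8 | 3-[2,4-bis(methoxymethoxy)-3-(3-methylbut-2-enyl)phenyl]-5,7-dihydroxy-6-[3-methyl-3-(triethylsilyloxy)butyl]-4H-chromen-4-one | CC(C)=CCc1c(OCOC)ccc(-c2coc3cc(O)c(CCC(C)(C)O[Si](CC)(CC)CC)c(O)c3c2=O)c1OCOC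
F5 | step 6 | 2-[2,4-bis(methoxymethoxy)-3-(3-methylbut-2-enyl)phenyl]-4,4,5,5-tetramethyl-1,3,2-dioxaborolane | CC(C)=CCc1c(OCOC)ccc(B2OC(C)(C)C(C)(C)O2)c1OCOC
F6 | step 6 | methyl 2-acetyl-3-oxobutanoate | COC(=O)C(C(C)=O)C(C)=O
F7 | step 6 | methyl (E)-2-acetyl-5-(dimethylamino)-3-oxopent-4-enoate | COC(=O)C(C(C)=O)C(=O)/C=C/N(C)C
F8 | step 6 | methyl 2-methyl-4-oxo-4H-pyran-3-carboxylate | COC(=O)c1c(C)occc1=O
F9 | step 6 | methyl 5-bromo-2-methyl-4-oxo-4H-pyran-3-carboxylate | COC(=O)c1c(C)occ(Br)c1=O
F10 | step 9 | methyl 5-[2,4-dihydroxy-3-(3-methylbut-2-enyl)phenyl]-2-methyl-4-oxo-4H-pyran-3-carboxylate | COC(=O)c1c(C)occ(-c2ccc(O)c(CC=C(C)C)c2O)c1=O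
F11 | step 9 | methyl 5-[2,4-bis(tert-butyldimethylsilyloxy)-3-(3-methylbut-2-enyl)phenyl]-2-methyl-4-oxo-4H-pyran-3-carboxylate | COC(=O)c1c(C)occ(-c2ccc(O[Si](C)(C)C(C)(C)C)c(CC=C(C)C)c2O[Si](C)(C)C(C)(C)C)c1=O
F12 | step 9 | methyl 5-[2,4-bis(tert-butyldimethylsilyloxy)-3-(3-methylbut-2-enyl)phenyl]-2-(lithiomethyl)-4-oxo-4H-pyran-3-carboxylate | [Li]Cc1occ(-c2ccc(O[Si](C)(C)C(C)(C)C)c(CC=C(C)C)c2O[Si](C)(C)C(C)(C)C)c(=O)c1C(=O)OC
F13 | step 9 | methyl 5-[2,4-bis(tert-butyldimethylsilyloxy)-3-(3-methylbut-2-enyl)phenyl]-2-(6-hydroxy-6-methyl-2-oxoheptyl)-4-oxo-4H-pyran-3-carboxylate | COC(=O)c1c(CC(=O)CCCC(C)(C)O)occ(-c2ccc(O[Si](C)(C)C(C)(C)C)c(CC=C(C)C)c2O[Si](C)(C)C(C)(C)C)c1=O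
F14 | step 9 | 3-[2,4-bis(tert-butyldimethylsilyloxy)-3-(3-methylbut-2-enyl)phenyl]-5,7-dihydroxy-6-(3-hydroxy-3-methylbutyl)-4H-chromen-4-one | CC(C)=CCc1c(O[Si](C)(C)C(C)(C)C)ccc(-c2coc3cc(O)c(CCC(C)(C)O)c(O)c3c2=O)c1O[Si](C)(C)C(C)(C)C
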